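The ten-membered carbocycle (C1–C10) is closed between C9 and C10 by an intramolecular nitrile oxide–alkene cycloaddition. The step exploits the 1,3-related oxygens on C8 and C10 across the C9 methylene, with C10 next to the C1 carbonyl: an isoxazoline whose carbon is C10 and whose oxygen sits on C8 is this array in masked form. One operation forms C9–C10 and O–C8, closes the carbocycle and the bridging isoxazoline, and sets C8. The precursor is the cis-fused 4,5-epoxy-6,12-lactone, made from nerol, carrying a C7 vinyl group (C8=C9) and, at the other end of the C1–C3 chain, a silyl-protected nitro alcohol (C10 nitromethyl, C1 carbinol).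

Key step: step 11

Remark (labels): atoms carry the germacranolide labels of the target: C1 ketone carbon, C2, C3, C4 (methyl, epoxide), C5 (epoxide), C6 (lactone oxygen), C7, C8 (methacrylate), C9, C10 (methyl, acetate), C11, C12 (lactone carbonyl), C13 (acetoxymethyl); CIP descriptors are recomputed for each compound, so a label can change its descriptor without any change at the centre.

Remark (C1): the C1 silyloxy centre is a spectator that ends as the ketone; it is set as 1R, because for a non-chelating silyl ether the Felkin–Anh preference at C1 then agrees with chelation through the C8 alkoxide in the methyl addition to C10, whereas the 1S epimer would set the two effects against each other.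

Remark (C11): C13 has to end cis to the C7 substituent, which enolate alkylation would not give; it is therefore brought in as an exocyclic methylene on the allylating reagent and oxygenated by conjugate borylation with kinetic protonation.

Assumption: the inda-box antipode used in step 9 is the one that directs nitromethane to the Si face of the aldehyde (1R); both antipodes are available.

Step 1
Reactants: 1 acrolein; 2 methyl acrylate
Product: 3 methyl 3-hydroxy-2-methylidenepent-4-enoate (racemic)
Conditions: DABCO (0.1 equiv), excess methyl acrylate as solvent, rt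
Reagents that add atoms: none
Why: Morita–Baylis–Hillman reaction, in which the amine adds reversibly to the acrylate and the resulting enolate attacks the aldehyde carbonyl of acrolein; the carbinol centre is lost in step 2, so the racemate suffices.

Step 2
Reactants: 3 methyl 3-hydroxy-2-methylidenepent-4-enoate
Product: 4 methyl (2Z)-2-(bromomethyl)penta-2,4-dienoate
Conditions: PBr3 (0.4 equiv), Et2O, −10 → 0 °C
Reagents that add atoms: phosphorus tribromide, BrP(Br)Br
Why: SN2′ bromination of a Baylis–Hillman alcohol with allylic transposition, which should give the conjugated dienoate with the vinyl group trans to the ester; any allylic regioisomer of the bromide would lead to the same dienylindium species in step 5.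

Step 3
Reactants: 5 nerol
Product: 6 (2S,3R)-2,3-epoxynerol, [(2S,3R)-3-methyl-3-(4-methylpent-3-en-1-yl)oxiran-2-yl]methanol
Conditions: Ti(OiPr)4 (10 mol%), L-(+)-diethyl tartrate (13 mol%), tBuOOH (anhydrous, isooctane), 4 Å MS, CH2Cl2, −20 °C
Reagents that add atoms: tert-butyl hydroperoxide, CC(C)(C)OO
Why: Sharpless asymmetric epoxidation, which touches only the allylic alcohol alkene; L-(+)-tartrate should deliver oxygen to the face that gives 2S,3R (C5 S, C4 R), and the Z geometry of nerol places the chain and the hydroxymethyl group cis on the epoxide as the target requires.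

Step 4
Reactants: 6 (2S,3R)-2,3-epoxynerol
Product: 7 (2R,3R)-3-methyl-3-(4-methylpent-3-en-1-yl)oxirane-2-carbaldehyde
Conditions: Dess–Martin periodinane (1.3 equiv), NaHCO3, CH2Cl2, 0 °C → rt; used crude
Reagents that add atoms: none
Why: Dess–Martin oxidation under buffered, non-epimerising conditions; the centres are untouched and only the CIP descriptor of the aldehyde-bearing carbon changes.

Step 5
Reactants: 7 epoxy aldehyde; 4 methyl (2Z)-2-(bromomethyl)penta-2,4-dienoate
Product: 9 (4R,5S)-4-ethenyl-3-methylidene-5-[(2S,3R)-3-methyl-3-(4-methylpent-3-en-1-yl)oxiran-2-yl]oxolan-2-one, via syn-hydroxy ester 8 (not isolated)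
Conditions: In powder (1.5 equiv), THF–H2O (1:1), rt; crude adduct then PPTS (0.2 equiv), PhMe, 60 °C
Reagents that add atoms: none
Why: Barbier allylation, in which indium inserts into the C–Br bond of 4 and the dienylindium attacks the aldehyde through its central carbon in a chair transition state, the vinyl group cis to the metal-bearing CH2 giving the syn C6/C7 relationship and Felkin–Anh approach anti to the C5–O bond of the cis-epoxy aldehyde giving 6S, after which mild acid lactonisation of 8 should close the cis-disubstituted γ-lactone.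

Step 6
Reactants: 9 α-methylene lactone
Product: 11 (3R,4R,5S)-4-ethenyl-3-(hydroxymethyl)-5-[(2S,3R)-3-methyl-3-(4-methylpent-3-en-1-yl)oxiran-2-yl]oxolan-2-one, via C13 pinacol boronate 10 (not isolated)
Conditions: B2pin2 (1.1 equiv), CuCl (5 mol%), Xantphos (5 mol%), NaOtBu (10 mol%), MeOH (2 equiv), THF, rt; then NaBO3·4H2O, THF–H2O, rt
Reagents that add atoms: sodium perborate, [Na+].[O-]OB=O (oxygen of the C13 hydroxyl); bis(pinacolato)diboron, CC1(C)OB(OC1(C)C)B1OC(C)(C)C(C)(C)O1 (boryl group of 10)
Why: copper-catalysed conjugate borylation of the exocyclic enoate followed by perborate oxidation of the C–B bond; the copper enolate should be protonated by methanol on the lactone face opposite the C6 and C7 substituents, which places C13 cis to both (11R), and the unactivated alkenes and the epoxide do not react.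

Step 7
Reactants: 11 hydroxymethyl lactone
Product: 12 [(3R,4R,5S)-4-ethenyl-5-[(2S,3R)-3-methyl-3-(4-methylpent-3-en-1-yl)oxiran-2-yl]-2-oxooxolan-3-yl]methyl acetate
Conditions: Ac2O (1.5 equiv), pyridine, DMAP (5 mol%), CH2Cl2, 0 °C
Reagents that add atoms: acetic anhydride, CC(=O)OC(C)=O
Why: DMAP-catalysed acetylation of the primary alcohol at 0 °C with a weak base, conditions too mild to eliminate the β-acetoxy lactone or epimerise C11.

Step 8
Reactants: 12 acetate
Product: 14 [(3R,4R,5S)-4-ethenyl-5-[(2S,3R)-3-methyl-3-(3-oxopropyl)oxiran-2-yl]-2-oxooxolan-3-yl]methyl acetate, via secondary ozonide 13 (not isolated)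
Conditions: O3 (1 equiv, Sudan Red 7B end point), CH2Cl2, −78 °C; then PPh3, −78 °C → rt
Reagents that add atoms: ozone, [O-][O+]=O
Why: chemoselective ozonolysis, since electrophilic ozone cleaves the electron-rich trisubstituted C1=C(CH3)2 alkene much faster than the monosubstituted C8=C9 vinyl group, and phosphine reduction of ozonide 13 should give the C1 aldehyde.

Step 9
Reactants: 14 aldehyde; 15 nitromethane
Product: 16 [(3R,4R,5S)-4-ethenyl-5-[(2S,3R)-3-[(3R)-3-hydroxy-4-nitrobutyl]-3-methyloxiran-2-yl]-2-oxooxolan-3-yl]methyl acetate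
Conditions: MeNO2 (10 equiv), Cu(OAc)2·H2O (5 mol%), indane-fused bis(oxazoline) ligand (inda-box, 5.5 mol%, antipode for Si-face attack), EtOH, rt; used without chromatography
Reagents that add atoms: none
Why: catalytic asymmetric Henry (nitroaldol) reaction, in which the Cu(OAc)2–bis(oxazoline) complex should deliver the nitromethyl carbon (C10) to the Si face of the aldehyde and set 1R under catalyst control, the nearest stereocentre (C4) being too remote to interfere.

Step 10
Reactants: 16 nitro alcohol
Product: 17 [(3R,4R,5S)-5-[(2S,3R)-3-[(3R)-3-(tert-butyldimethylsilyloxy)-4-nitrobutyl]-3-methyloxiran-2-yl]-4-ethenyl-2-oxooxolan-3-yl]methyl acetate (the nitro alkene precursor)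
Conditions: TBSCl (1.5 equiv), imidazole (3 equiv), DMF, rt
Reagents that add atoms: tert-butyldimethylsilyl chloride, CC(C)(C)[Si](C)(C)Cl
Why: silylation of the secondary alcohol under acid-free conditions, which removes the hydroxyl that could open the C4–C5 epoxide and installs the bulky non-chelating group on C1.

Step 11
Reactants: 17 nitro alkene
Product: 19 (1R,4R,5S,6S,7R,8S,11R)-13-acetoxy-1-(tert-butyldimethylsilyloxy)-4,5-epoxy-6,12-olide with an isoxazoline bridging C8 (oxygen) and C10 (C=N) of the ten-membered ring, via nitrile oxide 18 (not isolated)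
Conditions: PhNCO (4 equiv), Et3N (0.3 equiv), PhMe, 0.002 M (17 added over 12 h by syringe pump), 25 → 50 °C
Reagents that add atoms: none
Why: Triethylamine forms the nitronate of 17, which is O-carbamoylated by the isocyanate and loses N-phenylcarbamic acid to give nitrile oxide 18, and 18 then adds to the C8=C9 vinyl group in a concerted [3+2] cycloaddition. The closest known reaction type is the intramolecular nitrile oxide–alkene cycloaddition that closes medium and large carbocycles as bridged 3,5-disubstituted isoxazolines. The isoxazoline is closed by the cycloaddition itself (C10–C9 and O–C8), and the ten-membered carbocycle by the C9–C10 bond in the bridged mode, both alkene carbons lying inside the new carbocycle, whereas the fused mode would give a nine-membered ring and the electronically disfavoured 4-substituted isoxazoline. The new C8 centre is controlled by the adjacent C7 centre: in the staggered transition state the forming C8–O bond should lie anti to the bulky C7–C11 bond while the tether leaves through C6, which puts oxygen on the face that gives 8S. The step needs bridged regiochemistry and ring closure ahead of furoxan dimerisation; the first is secured by the monosubstituted alkene (oxygen to the substituted carbon) and the seven-atom C1–C7 tether, the second by high dilution with slow addition, by the cis-epoxide and cis-lactone that fold C10 toward C9, and by the α-silyloxy group that slows dimerisation. Since the reagents are only an isocyanate and a catalytic amine, the epoxide, both esters and the silyl ether are not at risk.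

Step 12
Reactants: 19 bridged isoxazoline
Product: 21 (1R,4R,5S,6S,7S,8S,11R)-13-acetoxy-1-(tert-butyldimethylsilyloxy)-4,5-epoxy-8-hydroxy-10-oxo ten-membered 6,12-olide, via β-hydroxy imine 20 (not isolated)
Conditions: Raney Ni (W-2), H2 (1 atm), B(OH)3 (3 equiv), MeOH–H2O (5:1), rt
Reagents that add atoms: water, O
Why: hydrogenolysis of the isoxazoline N–O bond over Raney Ni and boric-acid-buffered hydrolysis of imine 20, the standard unmasking of an isoxazoline to a β-hydroxy ketone, which should leave the C8 configuration, the silyl ether, the epoxide and the esters untouched.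

Step 13
Reactants: 21 β-hydroxy ketone
Product: 22 (1R,4R,5S,6S,7S,8S,10R,11R)-13-acetoxy-1-(tert-butyldimethylsilyloxy)-4,5-epoxy-8,10-dihydroxy-10-methyl ten-membered 6,12-olide
Conditions: MeTi(OiPr)3 (5 equiv), Et2O–THF, −30 → 0 °C; aq. NH4Cl
Reagents that add atoms: methyltitanium triisopropoxide, C[Ti](OC(C)C)(OC(C)C)OC(C)C
Why: organotitanium 1,2-addition that attacks only the ketone (lactone, acetate and epoxide are inert); methyl should be delivered anti to the C8 substituent of the six-membered chelate formed by the C8 titanium alkoxide and the C10 carbonyl, the same face that the Felkin–Anh model predicts for the 1R silyloxy centre, giving 10R (C8–O and C10–O cis on the ring, C10–O and C1–O trans).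

Step 14
Reactants: 22 diol
Product: 23 the C8 methacrylate of 22 (1R,4R,5S,6S,7S,8S,10R,11R)
Conditions: methacrylic anhydride (1.5 equiv), Et3N (2 equiv), DMAP (0.2 equiv), CH2Cl2, 0 °C → rt
Reagents that add atoms: methacrylic anhydride, C=C(C)C(=O)OC(=O)C(C)=C
Why: DMAP-catalysed acylation, in which the secondary C8 alcohol should be esterified while the tertiary C10 alcohol next to the silyloxy-bearing C1 does not react at this temperature.

Step 15
Reactants: 23 silyl ether
Product: 24 (1R,4R,5S,6S,7S,8S,10R,11R)-13-acetoxy-4,5-epoxy-1,10-dihydroxy-10-methyl-8-methacryloyloxy ten-membered 6,12-olide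
Conditions: HF·pyridine, pyridine, THF, 0 °C → rt
Reagents that add atoms: none
Why: fluoride cleavage of the secondary silyl ether with pyridine-buffered HF, conditions under which the trisubstituted epoxide, the esters and the methacrylate are expected to be stable.

Step 16
Reactants: 24 1,10-diol
Product: 25 (4R,5S,6S,7S,8S,10R,11R)-13-acetoxy-4,5-epoxy-10-hydroxy-10-methyl-8-methacryloyloxy-1-oxo ten-membered 6,12-olide
Conditions: IBX (2 equiv), DMSO, rt
Reagents that add atoms: none
Why: IBX oxidation of the secondary C1 alcohol, a reagent that converts 1,2-diols to α-hydroxy ketones without C–C cleavage and cannot oxidise the tertiary C10 alcohol; the C1 centre, having served its purpose, is removed.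

Step 17
Reactants: 25 α-hydroxy ketone
Product: 26 target (4R,5S,6S,7S,8S,10R,11R)-10,13-diacetoxy-4,5-epoxy-8-methacryloyloxy-1-oxo ten-membered 6,12-olide
Conditions: Ac2O (10 equiv), DMAP (3 equiv), CH2Cl2, 25 → 40 °C
Reagents that add atoms: acetic anhydride, CC(=O)OC(C)=O
Why: Steglich-type acetylation of the tertiary α-ketol hydroxyl with excess anhydride and DMAP, placed last so that no free neighbouring hydroxyl is left for acyl migration.

Compound list
1 | acrolein | C=CC=O | starting material
2 | methyl acrylate | C=CC(=O)OC | starting material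
3 | methyl 3-hydroxy-2-methylidenepent-4-enoate (racemic) | C=CC(O)C(=C)C(=O)OC | intermediate
4 | methyl (2Z)-2-(bromomethyl)penta-2,4-dienoate | C=C/C=C(\CBr)C(=O)OC | intermediate
5 | nerol | CC(C)=CCC/C(C)=C\CO | starting material
6 | (2S,3R)-2,3-epoxynerol | CC(C)=CCC[C@@]1(C)O[C@H]1CO | intermediate
7 | (2R,3R)-3-methyl-3-(4-methylpent-3-en-1-yl)oxirane-2-carbaldehyde | CC(C)=CCC[C@@]1(C)O[C@H]1C=O | intermediate
8 | methyl (3R,4S)-3-ethenyl-4-hydroxy-2-methylidene-4-[(2S,3R)-3-methyl-3-(4-methylpent-3-en-1-yl)oxiran-2-yl]butanoate (not isolated) | CC(C)=CCC[C@@]1(C)O[C@H]1[C@@H](O)[C@H](C=C)C(=C)C(=O)OC | intermediate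
9 | (4R,5S)-4-ethenyl-3-methylidene-5-[(2S,3R)-3-methyl-3-(4-methylpent-3-en-1-yl)oxiran-2-yl]oxolan-2-one | CC(C)=CCC[C@@]1(C)O[C@H]1[C@H]1OC(=O)C(=C)[C@H]1C=C | intermediate
10 | (3S,4R,5S)-4-ethenyl-5-[(2S,3R)-3-methyl-3-(4-methylpent-3-en-1-yl)oxiran-2-yl]-3-[(4,4,5,5-tetramethyl-1,3,2-dioxaborolan-2-yl)methyl]oxolan-2-one (not isolated) | CC(C)=CCC[C@@]1(C)O[C@H]1[C@H]1OC(=O)[C@@H](CB2OC(C)(C)C(C)(C)O2)[C@H]1C=C | intermediate
11 | (3R,4R,5S)-4-ethenyl-3-(hydroxymethyl)-5-[(2S,3R)-3-methyl-3-(4-methylpent-3-en-1-yl)oxiran-2-yl]oxolan-2-one | CC(C)=CCC[C@@]1(C)O[C@H]1[C@H]1OC(=O)[C@@H](CO)[C@H]1C=C | intermediate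
12 | [(3R,4R,5S)-4-ethenyl-5-[(2S,3R)-3-methyl-3-(4-methylpent-3-en-1-yl)oxiran-2-yl]-2-oxooxolan-3-yl]methyl acetate | CC(C)=CCC[C@@]1(C)O[C@H]1[C@H]1OC(=O)[C@@H](COC(C)=O)[C@H]1C=C | intermediate
13 | secondary ozonide (3,3-dimethyl-1,2,4-trioxolane) of the distal alkene of 12, mixture at the trioxolane carbon (not isolated) | CC1(C)OOC(CC[C@@]2(C)O[C@H]2[C@H]2OC(=O)[C@@H](COC(C)=O)[C@H]2C=C)O1 | intermediate
14 | [(3R,4R,5S)-4-ethenyl-5-[(2S,3R)-3-methyl-3-(3-oxopropyl)oxiran-2-yl]-2-oxooxolan-3-yl]methyl acetate | O=CCC[C@@]1(C)O[C@H]1[C@H]1OC(=O)[C@@H](COC(C)=O)[C@H]1C=C | intermediate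
15 | nitromethane | C[N+](=O)[O-] | starting material
16 | [(3R,4R,5S)-4-ethenyl-5-[(2S,3R)-3-[(3R)-3-hydroxy-4-nitrobutyl]-3-methyloxiran-2-yl]-2-oxooxolan-3-yl]methyl acetate | O=[N+]([O-])C[C@H](O)CC[C@@]1(C)O[C@H]1[C@H]1OC(=O)[C@@H](COC(C)=O)[C@H]1C=C | intermediate
17 | [(3R,4R,5S)-5-[(2S,3R)-3-[(3R)-3-(tert-butyldimethylsilyloxy)-4-nitrobutyl]-3-methyloxiran-2-yl]-4-ethenyl-2-oxooxolan-3-yl]methyl acetate | O=[N+]([O-])C[C@H](O[Si](C)(C)C(C)(C)C)CC[C@@]1(C)O[C@H]1[C@H]1OC(=O)[C@@H](COC(C)=O)[C@H]1C=C | intermediate
18 | nitrile oxide from 17, C10 as C≡N–O (not isolated) | [O-][N+]#C[C@H](O[Si](C)(C)C(C)(C)C)CC[C@@]1(C)O[C@H]1[C@H]1OC(=O)[C@@H](COC(C)=O)[C@H]1C=C | intermediate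
19 | (1R,4R,5S,6S,7R,8S,11R) isoxazoline-bridged ten-membered epoxy lactone: O on C8, C=N at C10, C1 OTBS, C13 OAc | O3[C@H]1CC(=N3)[C@H](O[Si](C)(C)C(C)(C)C)CC[C@@]2(C)O[C@H]2[C@H]2OC(=O)[C@@H](COC(C)=O)[C@H]21 | intermediate
20 | (1R,4R,5S,6S,7S,8S,11R) C8-hydroxy C10-imine (not isolated) | O[C@H]1CC(=N)[C@H](O[Si](C)(C)C(C)(C)C)CC[C@@]2(C)O[C@H]2[C@H]2OC(=O)[C@@H](COC(C)=O)[C@H]21 | intermediate
21 | (1R,4R,5S,6S,7S,8S,11R) C8-hydroxy C10-ketone, C1 OTBS | O[C@H]1CC(=O)[C@H](O[Si](C)(C)C(C)(C)C)CC[C@@]2(C)O[C@H]2[C@H]2OC(=O)[C@@H](COC(C)=O)[C@H]21 | intermediate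
22 | (1R,4R,5S,6S,7S,8S,10R,11R) C8,C10-diol with C10 methyl, C1 OTBS | O[C@H]1C[C@@](C)(O)[C@H](O[Si](C)(C)C(C)(C)C)CC[C@@]2(C)O[C@H]2[C@H]2OC(=O)[C@@H](COC(C)=O)[C@H]21 | intermediate
23 | C8 methacrylate of 22 | C=C(C)C(=O)O[C@H]1C[C@@](C)(O)[C@H](O[Si](C)(C)C(C)(C)C)CC[C@@]2(C)O[C@H]2[C@H]2OC(=O)[C@@H](COC(C)=O)[C@H]21 | intermediate
24 | (1R,4R,5S,6S,7S,8S,10R,11R) C1,C10-diol, C8 methacrylate | C=C(C)C(=O)O[C@H]1C[C@@](C)(O)[C@H](O)CC[C@@]2(C)O[C@H]2[C@H]2OC(=O)[C@@H](COC(C)=O)[C@H]21 | intermediate
25 | (4R,5S,6S,7S,8S,10R,11R) C1 ketone, C10 tertiary alcohol, C8 methacrylate | C=C(C)C(=O)O[C@H]1C[C@@](C)(O)C(=O)CC[C@@]2(C)O[C@H]2[C@H]2OC(=O)[C@@H](COC(C)=O)[C@H]21 | intermediate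
26 | CNP0166747.1, (4R,5S,6S,7S,8S,10R,11R)-10,13-diacetoxy-4,5-epoxy-8-methacryloyloxy-1-oxogermacran-6,12-olide | C=C(C)C(=O)O[C@H]1C[C@@](C)(OC(C)=O)C(=O)CC[C@@]2(C)O[C@H]2[C@H]2OC(=O)[C@@H](COC(C)=O)[C@H]21 | target

Total step count: 17. Longest linear sequence: 15 steps (nerol 5 to target 26, steps 3–17); steps 1 and 2 prepare reagent 4.

Steps most likely to fail

Step 11. Dimerisation or oligomerisation of the nitrile oxide may outrun the ten-membered ring closure, the dipole may close in the fused sense, or it may add to the other face of the vinyl group. The fallback sets out from 17 and uses a nitronate dipole that cannot dimerise. TMSCl and Et3N in benzene should convert 17 into trimethylsilyl nitronate F1. On heating under dilution F1 should undergo intramolecular nitronate–alkene cycloaddition to N-(trimethylsilyloxy)isoxazolidine F2, forming the same C9–C10 and O–C8 bonds. Loss of trimethylsilanol from F2 (buffered TBAF/AcOH at 0 °C) returns to the route at 19.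

Step 13. Methyl may be delivered to the wrong face of the C10 carbonyl if the ring conformation overrides chelation, or a sluggish addition may let the C8 alkoxide translactonise. The fallback sets out from 21 and brings oxygen, not carbon, to the accessible face. Petasis methylenation (Cp2TiMe2, PhMe, 65 °C) should give C10-methylidene alcohol F3. Mukaiyama hydration (Co(acac)2 cat., PhSiH3, O2, THF, rt) then forms the tertiary alcohol by trapping the C10 radical with O2 from the exposed side, the complementary facial outcome, and comes back to the route at 22.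

Step 5. The syn C6/C7 relationship or the Felkin facial preference may erode, the dienylindium species may attack through a terminal carbon, or the aqueous medium may open the epoxy aldehyde. The fallback sets out from 4 (with 7) and replaces the Barbier reaction by an allylboration through a closed transition state. Borylation of 4 (B2pin2, Pd2(dba)3 cat., PhMe, rt) should give allylboronate F4, methyl (2E)-2-[(pinacolatoboryl)methyl]penta-2,4-dienoate. F4 should add to 7 in PhMe at 40 °C through a six-membered chair, its vinyl group cis to the boron-bearing CH2 enforcing the syn relationship, to give borate ester F5. Aqueous work-up of F5 releases hydroxy ester 8, where the fallback rejoins the route before lactonisation to 9.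

Further compounds
F1 | step 11 | trimethylsilyl nitronate of 17 | C[Si](C)(C)O[N+]([O-])=C[C@H](O[Si](C)(C)C(C)(C)C)CC[C@@]1(C)O[C@H]1[C@H]1OC(=O)[C@@H](COC(C)=O)[C@H]1C=C
F2 | step 11 | N-(trimethylsilyloxy)isoxazolidine bridging C8 and C10 (C10 and N configuration not fixed) | C[Si](C)(C)ON3O[C@H]1CC3[C@H](O[Si](C)(C)C(C)(C)C)CC[C@@]2(C)O[C@H]2[C@H]2OC(=O)[C@@H](COC(C)=O)[C@H]21
F3 | step 13 | C10-methylidene C8-alcohol | O[C@H]1CC(=C)[C@H](O[Si](C)(C)C(C)(C)C)CC[C@@]2(C)O[C@H]2[C@H]2OC(=O)[C@@H](COC(C)=O)[C@H]21
F4 | step 5 | methyl (2E)-2-[(4,4,5,5-tetramethyl-1,3,2-dioxaborolan-2-yl)methyl]penta-2,4-dienoate | C=C/C=C(\CB1OC(C)(C)C(C)(C)O1)C(=O)OC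
F5 | step 5 | O-(pinacolatoboryl) ether of hydroxy ester 8 | CC(C)=CCC[C@@]1(C)O[C@H]1[C@@H](OB2OC(C)(C)C(C)(C)O2)[C@H](C=C)C(=C)C(=O)OC
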